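(The numbers are assumed; the run is a simulation.)

- Trace the target back: it forms when reagent captures the first chain carrier, and the same capture makes the second chain carrier, which attacks starting material and gives by-product and a new first chain carrier.

starting material 0.10 M; reagent 0.900 equiv; transfer agent 0.0300 M; initiator 4.4 mol%; time 10 h

    2 first chain carrier → ended chains B (k1 = 6 × 10⁷ /M/s)
    initiator → 2 initiating radical (k2 = 0.14 /h)
    starting material + second chain carrier → by-product + first chain carrier (k3 = 9.6 × 10⁶ /M/h)
    reagent + first chain carrier ⇌ target + second chain carrier (K4 = 0.93, k4 = 1.8 × 10⁷ /M/h)
    2 idle radical → ended radicals (k5 = 7.3 × 10⁷ /M/s)
    2 second chain carrier → ended chains A (k6 = 3 × 10⁸ /M/s)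
    reagent + by-product ⇌ idle adduct, settled at all times (K7 = 11 /M)
    starting material + initiating radical → capped initiator + first chain carrier (k8 = 24000 /M/s)
    transfer agent + first chain carrier → side product + idle radical (k9 = 1.2 × 10⁵ /M/s)

- a species is counted by the starting material in it: one ended chains B counts as two
- amounts and yields of by-product count idle adduct too
- a step written with two of one species runs at k times the square of its concentration and takes two of it each time
- run time (flask): 10 h

- part of the starting material that has reacted at 10 h
- share of the unused reagent that is free and not bound as idle adduct, at 10 h

- Begin with the bench rule for a short chain, one starting material per initiating radical: the initiator has a half-life of 5.0 h and gives two radicals per decay, so by 10 h this flask has made 0.00663 M of them, which is 6.63% of the starting material.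
- Compute the rest as a correction: treat each capture of the first chain carrier as pseudo-first-order, at 3600 /s by the transfer agent, which ends the chain as idle radical, and at 450 /s by the reagent, which continues it, so the transfer agent wins.
- Take the ratio of the reagent's rate to the transfer agent's, 0.125 at the charge: this chain correction is the extra starting material spent per initiating radical.
- Trust the bench rule only while the correction stays small beside one, since it reaches one where [reagent]/[transfer agent] equals 24.0, and this flask charges 3.00.
- Commit to 7.46% reacted, and to 8.29 × 10⁻⁴ M of by-product; since K[reagent] is 0.99, about half of that is bound, which leaves 99.5% of the unused reagent free.
- Set beside this the forecast, 7.5% (7% to 8%) and 99.5% (99.2% to 99.7%), whose ground is that “The transfer agent captures the first chain carrier about eight times faster than the reagent does”; its correction of 14 per cent stands above my 12.5%.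
- Read 7.55% reacted and 99.5% free in this flask, both inside the forecast's ranges; the answer for reacted starting material in this flask has moved by 5 points when the initiator alone goes to 1.5 mol% or 7.2 mol%. Divide target 0.920% by side product 6.63% at 10.0 h for a reading of 0.139, higher than the correction of 0.125 at the charge. Raise the reagent to 1.50 equiv and the correction becomes 0.208, which predicts 8.01%; that neighbouring flask gives 8.15%.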